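**Assumption:** the target SMILES corresponds to (R)-1,1-bis(2,4,5-trimethoxyphenyl)propan-2-ol (the diarylmethine carbon is not a stereocentre); compounds 1 and 2 are taken as purchasable.

## Retrosynthetic overview

1. The only stereocentre (C2–OH) is set last, by enantioface-selective hydride delivery to the Cs-symmetric, prochiral ketone 1,1-bis(2,4,5-trimethoxyphenyl)propan-2-one.
2. That ketone is cut at both Ar–CH bonds at once: two molecules of 1,2,4-trimethoxybenzene plus the C3 unit 1,1-dimethoxypropan-2-one in a double Friedel–Crafts alkylation.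
3. No ring is formed; both benzene rings are bought intact, and the arene's own directing effects (C5 attack) give the 2,4,5-pattern.

## Route

**Step 1**
Reactants: 1 1,2,4-trimethoxybenzene (2.1 equiv); 2 1,1-dimethoxypropan-2-one (pyruvaldehyde dimethyl acetal, 1.0 equiv)
Product: 4 1,1-bis(2,4,5-trimethoxyphenyl)propan-2-one, via 1-methoxy-1-(2,4,5-trimethoxyphenyl)propan-2-one 3 (not isolated)
Conditions: TfOH (10 mol %), CH2Cl2, 0 °C → rt
Reagents that add atoms: none
Why: Double Friedel–Crafts alkylation: the acetal ionises to an oxocarbenium ion that is attacked by C5 of 1 (para to 2-OMe, ortho to 4-OMe), and the benzylic methyl ether 3 re-ionises to a cation stabilised by the o/p-methoxy groups despite the adjacent acyl group, which a second molecule of 1 captures; no stereocentre is formed.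

**Step 2**
Reactants: 4 1,1-bis(2,4,5-trimethoxyphenyl)propan-2-one
Product: 6 (R)-1,1-bis(2,4,5-trimethoxyphenyl)propan-2-ol, via O-boryl ether 5 (not isolated)
Conditions: (S)-2-methyl-CBS-oxazaborolidine (15 mol %), BH3·SMe2 (1.0 equiv), THF, −20 °C, slow addition of 4; then MeOH, aq. NH4Cl
Reagents that add atoms: none
Why: Corey–Bakshi–Shibata reduction breaks the mirror symmetry of ketone 4: the catalyst–borane complex binds the carbonyl lone pair on the methyl side, away from the very bulky diarylmethyl group, and delivers hydride intramolecularly to the Si face, which by analogy with acetophenone (large group = higher CIP priority) gives the (R)-carbinol; enolisation of 4 is harmless because the α-carbon is not stereogenic, and the ee (expected around 90 %) is checked by chiral HPLC and raised by recrystallisation.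

## Compound list

1 | 1,2,4-trimethoxybenzene | COc1ccc(OC)c(OC)c1 | starting material
2 | 1,1-dimethoxypropan-2-one (pyruvaldehyde dimethyl acetal) | CC(=O)C(OC)OC | starting material
3 | 1-methoxy-1-(2,4,5-trimethoxyphenyl)propan-2-one (racemic, transient) | COc1cc(OC)c(C(OC)C(C)=O)cc1OC | intermediate
4 | 1,1-bis(2,4,5-trimethoxyphenyl)propan-2-one | COc1cc(OC)c(C(c2cc(OC)c(OC)cc2OC)C(C)=O)cc1OC | intermediate
5 | (R)-1,1-bis(2,4,5-trimethoxyphenyl)propan-2-yl borinate (O–BH2 ether of 6) | COc1cc(OC)c(C(c2cc(OC)c(OC)cc2OC)[C@@H](C)OB)cc1OC | intermediate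
6 | (R)-1,1-bis(2,4,5-trimethoxyphenyl)propan-2-ol | COc1cc(OC)c(C(c2cc(OC)c(OC)cc2OC)[C@@H](C)O)cc1OC | target

## Summary

Total step count: 2
Longest linear sequence: 2

## Steps most likely to fail

The route has only two steps, so both are listed, and Step 2 is listed twice because it can fail in two independent ways.

**1. Step 2, insufficient enantioselectivity (methyl versus a flexible diarylmethyl group).** The fallback replaces catalytic asymmetric reduction by enzymatic kinetic resolution. It sets out from 4 and comes back at 6. NaBH4 in MeOH at 0 °C gives racemic 1,1-bis(2,4,5-trimethoxyphenyl)propan-2-ol F1. Candida antarctica lipase B (Novozym 435) with vinyl acetate in MTBE at 40 °C acylates the (R)-enantiomer preferentially (Kazlauskas rule, methyl = medium group) to give (R)-1,1-bis(2,4,5-trimethoxyphenyl)propan-2-yl acetate F2. The unreacted (S)-1,1-bis(2,4,5-trimethoxyphenyl)propan-2-ol F3 is separated by chromatography and recycled to 4 with Dess–Martin periodinane. Methanolysis of F2 (K2CO3, MeOH, rt) gives 6.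

**2. Step 1, second arylation stalls at 3 or acid causes side reactions (retro-Friedel–Crafts, benzofuran formation).** The fallback replaces cationic C–C bond formation by Pd-catalysed enolate arylation. It sets out from 1 and comes back at 4. NBS in MeCN at 0 °C gives 1-bromo-2,4,5-trimethoxybenzene F4. Mono-α-arylation of acetone ([Pd(cinnamyl)Cl]2/Mor-DalPhos, Cs2CO3, acetone, 90 °C) gives 1-(2,4,5-trimethoxyphenyl)propan-2-one F5. A second α-arylation of F5 with F4 (Pd(OAc)2/XPhos, Cs2CO3, toluene, 100 °C) occurs at the more acidic benzylic carbon and gives 4.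

**3. Step 2, second failure mode: the hindered carbonyl of 4 is not reduced selectively by any hydride catalyst.** The fallback sets the stereocentre by C–C instead of C–H bond formation on a different Cs-symmetric precursor. It sets out from 1 and comes back at 6. Double Friedel–Crafts reaction of 1 with ethyl glyoxylate (TfOH cat., CH2Cl2, 0 °C → rt) gives ethyl 2,2-bis(2,4,5-trimethoxyphenyl)acetate F6. DIBAL-H in CH2Cl2 at −78 °C gives 2,2-bis(2,4,5-trimethoxyphenyl)acetaldehyde F7. Enantioselective methyl addition (Me2Zn, Ti(OiPr)4, 5 mol % (1S,2S)-1,2-bis(trifluoromethanesulfonamido)cyclohexane, toluene, −20 °C) gives 6. The ligand enantiomer is chosen by analogy with the known (R,R)-ligand → (S)-alcohol sense and would be confirmed by Mosher analysis.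

## Further compounds

F1 | step 2 | racemic 1,1-bis(2,4,5-trimethoxyphenyl)propan-2-ol | COc1cc(OC)c(C(c2cc(OC)c(OC)cc2OC)C(C)O)cc1OC
F2 | step 2 | (R)-1,1-bis(2,4,5-trimethoxyphenyl)propan-2-yl acetate | COc1cc(OC)c(C(c2cc(OC)c(OC)cc2OC)[C@@H](C)OC(C)=O)cc1OC
F3 | step 2 | (S)-1,1-bis(2,4,5-trimethoxyphenyl)propan-2-ol | COc1cc(OC)c(C(c2cc(OC)c(OC)cc2OC)[C@H](C)O)cc1OC
F4 | step 1 | 1-bromo-2,4,5-trimethoxybenzene | COc1cc(OC)c(Br)cc1OC
F5 | step 1 | 1-(2,4,5-trimethoxyphenyl)propan-2-one | COc1cc(OC)c(CC(C)=O)cc1OC
F6 | step 2 | ethyl 2,2-bis(2,4,5-trimethoxyphenyl)acetate | CCOC(=O)C(c1cc(OC)c(OC)cc1OC)c1cc(OC)c(OC)cc1OC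
F7 | step 2 | 2,2-bis(2,4,5-trimethoxyphenyl)acetaldehyde | COc1cc(OC)c(C(C=O)c2cc(OC)c(OC)cc2OC)cc1OC
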